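A small charge of free catalyst brings the target to 5.6% in elm and 10.1% in alder by the last reading.

common to all: free catalyst 16 mol%

| flask | starting material | gas phase | remark | time |
|---|---|---|---|---|
| elm | 11 mM | 8 mM (held) | run made earlier |  |
| alder | 24 mM | 8 mM (held) | run made earlier |  |
| flask | 16 mM | 8.0 mM (held) |  | 4.0 min |

| run | time / min | target / % | starting material / % |
|---|---|---|---|
| elm | 0.250 | 0.4 | 99.4 |
| elm | 0.833 | 1.9 | 98.3 |
| elm | 1.33 | 2.0 | 98.7 |
| elm | 2.00 | 2.9 | 96.8 |
| elm | 3.00 | 4.7 | 94.9 |
| elm | 4.00 | 5.6 | 94.3 |
| alder | 0.667 | 1.8 | 99.4 |
| alder | 1.33 | 3.3 | 96.0 |
| alder | 2.00 | 5.3 | 94.5 |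
| alder | 2.50 | 7.6 | 91.7 |
| alder | 3.00 | 8.4 | 91.3 |
| alder | 4.00 | 10.1 | 89.7 |

(standard deviation of a reading: 0.5 percentage points)

- at the start none of the gas is dissolved
- the earlier runs were read with a standard deviation of 0.5 percentage points
- what may be going on: gas phase <-> dissolved gas; starting material + dissolved gas + free catalyst -> free catalyst + target; 2 free catalyst -> spent catalyst A; dissolved gas + free catalyst -> spent catalyst B; target <-> isomer of the product

* target at 4.0 min, in percent of the starting material charged
* concentration of dissolved gas in solution at 2.0 min, in percent of saturation
* the change that raises the amount of target at 4.0 min, in percent of the starting material charged most ("none" if none brings more than 2 percentage points) (noon / midnight / dawn / none)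
* amount of target at 4.0 min, in percent of the starting material charged, after midnight

- noon: doubling the saturation concentration of gas phase, all else as stated
- midnight: doubling the amount of free catalyst, all else as stated
- dawn: doubling the transfer coefficient of the gas phase, all else as stated

Suppose the step to target runs at k·A·G·C, with A the starting material, G the dissolved gas, C the free catalyst and k its constant. I divide by A and integrate: the logarithm of A charged over A present equals k times the area under G·C. A has left the right side (pseudo-first-order in starting material), and at small conversion that logarithm is the fraction turned over. So the fraction should follow the catalyst concentration charged: 1.76 mM in elm, 3.84 mM in alder, 2.56 mM in this flask. Catalyst divided by fraction gives a price of conversion: 31.4 mM in elm and 38.0 mM in alder, so the yield grows more slowly than the catalyst. A straight line between them gives 34.0 mM here, hence a yield of 7.53%.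

The weak link is that each price rests on one reading with a scatter of 0.5 percentage points. The loss of starting material reads the same conversion, if little isomer forms, so I average the two. The price Q, catalyst charged over the mean fraction at the last reading, becomes 31.2 mM in elm and 37.6 mM in alder, rising 3.12 per unit of catalyst. This flask then stands at 33.6 mM, and I commit to 7.61%. Extended past alder to twice this flask's catalyst, the line gives 12.3% for midnight, an estimated gain of 4.7 points, more than the 2 points needed. No run moves the gas, so I put no figure on noon, dawn or the dissolved gas, and I name midnight on this estimated gain.

The forecast gives 7.6%, 90%, noon and 13%, holding that “Doubling saturation doubles dissolved gas without that penalty”.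

The flask gives 7.48% at 4.0 min, and its dissolved gas stands at 44.6% of saturation at 2.0 min. The best change is midnight, worth 4.6 points against 1.1 points for noon and 0.82 points for dawn, and after it the target stands at 12.1%.

    gas phase ⇌ dissolved gas, rate k1*(csat - [dissolved gas]) (kL = 0.468 min⁻¹)
    starting material + dissolved gas + free catalyst → free catalyst + target (k = 6330 M⁻² min⁻¹)
    2 free catalyst → spent catalyst A (k = 16.1 M⁻¹ min⁻¹)
    dissolved gas + free catalyst → spent catalyst B (k = 149 M⁻¹ min⁻¹)
    target ⇌ isomer of the product (K = 0.600, k = 0.0396 min⁻¹)

This flask's Q comes out at 32.9 mM against the 33.6 mM I reckoned, and the line through Q, carried below elm, gives a mean fraction of 3.55% for the same flask with 6.4 mol% of free catalyst, where the target stands at 3.41% and 96% of the starting material is left. At 1.50 min this flask loses free catalyst to spent catalyst B 9.1 times as fast as to spent catalyst A. By 4.00 min its free catalyst is down to 11.5%, with 77.5% of the charge as spent catalyst B.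

The numbers in the tables were computed with made-up constants; noise was put on by code.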